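## Retrosynthetic overview

1. The C13 isopropyl group is added last by radical alkylation of the only free quinone C–H. The quinone comes from CAN oxidation of an 11,12,14-trimethoxyarene.
2. Ring A is a cyclohexenone that is gem-dimethylated at C4, then stripped of its C=C and C3=O (H2, then Wolff–Kishner).
3. Key disconnection C5–C6: an enantioselective, desymmetrising intramolecular Michael addition of an aryl methyl ketone onto a prochiral p-quinol (cyclohexadienone). It closes ring B and sets C5 and C10; O-10 then closes onto C7 to give the oxygen bridge.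
4. The p-quinol comes from the lateral dianion of 2,4,5-trimethoxy-6-methylbenzoic acid and p-benzoquinone monoketal (made by oxidative dearomatisation of 4-methoxyphenol), with CO2Li converted to COCH3 by MeLi.
5. Ring order: ring C (purchased arene) → ring A (dearomatised phenol) → ring B and the oxygen bridge together → quinone.

Assumption 1: the SMILES is taken as authoritative. In icetexane numbering (ring A = C1–C5, C10; C6, C7; ring C = C8, C9, C11–C14; C20 = CH2 between C9 and C10) it is (5R,7S,10S), with O-10 and H-5 cis, i.e. komaroviquinone.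

Assumption 2: the sense of induction of the cinchonidinium catalyst in step 4 is not predictable with confidence. If it gives the antipode, the pseudo-enantiomeric cinchoninium salt is used instead.

## Route

Step 1
Reactants: 1 4-methoxyphenol
Product: 2 4,4-dimethoxycyclohexa-2,5-dien-1-one
Conditions: PhI(OAc)2 (1.05 equiv), MeOH, 0 °C → rt
Reagents that add atoms: methanol CO
Why: Oxidative dearomatisation of a p-alkoxyphenol by the trivalent-iodine oxidant, with methanol trapping the phenoxenium ion at C4, gives the symmetric cross-conjugated dienone ketal (no stereocentre).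

Step 2
Reactants: 3 2,4,5-trimethoxybenzoic acid
Product: 4 2,4,5-trimethoxy-6-methylbenzoic acid
Conditions: s-BuLi (2.2 equiv), TMEDA, THF, −78 °C; MeI, −78 °C → rt; aq. HCl
Reagents that add atoms: iodomethane CI
Why: Carboxylate-directed ortho-metalation takes place at the one position flanked by CO2Li and OMe, and the aryllithium is methylated by SN2 on MeI (no stereocentre).

Step 3
Reactants: 4 2,4,5-trimethoxy-6-methylbenzoic acid; 2 4,4-dimethoxycyclohexa-2,5-dien-1-one
Product: 8 4-[(2-acetyl-3,5,6-trimethoxyphenyl)methyl]-4-hydroxycyclohexa-2,5-dien-1-one, via dilithium carbinolate carboxylate 5 (not isolated), via trilithium gem-diolate 6 (not isolated), via hydroxy ketone dimethyl ketal 7 (not isolated)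
Conditions: LiN(iPr)2 (2.1 equiv), THF, −78 → 0 °C; 2, −78 °C; MeLi (5 equiv), −78 → 0 °C; inverse quench into 0.5 M HCl, THF, 0 °C, 30 min
Reagents that add atoms: methyllithium [Li]C; water O
Why: Lateral lithiation of the o-toluic acid dianion and kinetic 1,2-addition of this hard dilithio species to the dienone carbonyl are followed by the carboxylate-to-methyl-ketone reaction with MeLi (the gem-diolate blocks over-addition) and mild ketal hydrolysis, giving the achiral p-quinol in which C10 is still prochiral.

Step 4
Reactants: 8 4-[(2-acetyl-3,5,6-trimethoxyphenyl)methyl]-4-hydroxycyclohexa-2,5-dien-1-one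
Product: 10 methyl ketal enone (7-O-methyl ketal of 9; full name in the compound list), via bridged hemiketal enone 9 (not isolated)
Conditions: O-allyl-N-(9-anthracenylmethyl)cinchonidinium bromide (10 mol%), CsOH·H2O (0.5 equiv), toluene/CH2Cl2 7:1, 0.02 M, −40 °C; filter through silica; then camphorsulfonic acid (10 mol%), MeOH, rt
Reagents that add atoms: methanol CO
Why: Proposed new method: the chiral ammonium enolate of the hindered aryl methyl ketone (C6) adds intramolecularly to one of the two enantiotopic enone β-carbons of the prochiral dienone (7-membered ring-closing Michael addition, desymmetrisation); the short benzylic tether can deliver C6 only to the face of ring A that carries C20, so H-5 ends up cis to O-10, the ion-paired catalyst selects the enone arm and so sets C5 and C10 together, and O-10 at once traps the C7 ketone as the bridged hemiketal (C7 fixed by the bridge), which switches off retro-Michael and is then exchanged to the methyl ketal; the closest known reaction types are cinchona-ammonium phase-transfer Michael additions of aryl methyl ketone enolates to enones and amine- or base-catalysed desymmetrising intramolecular Michael additions to 4,4-disubstituted cyclohexadienones.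

Step 5
Reactants: 10 methyl ketal enone
Product: 11 gem-dimethyl enone (4,4-dimethyl derivative of 10)
Conditions: KOtBu (3 equiv), MeI (8 equiv), THF, −20 °C → rt
Reagents that add atoms: iodomethane CI
Why: The enone has acidic hydrogens only at C4 (the γ-carbon C10 is quaternary), so exhaustive α′-enolate alkylation installs the gem-dimethyl group, while the closed methyl ketal prevents ring opening and retro-Michael and so protects C5 and C10.

Step 6
Reactants: 11 gem-dimethyl enone
Product: 12 saturated ketone (1,2-dihydro derivative of 11)
Conditions: H2 (1 atm), 10% Pd/C, EtOAc, rt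
Reagents that add atoms: none
Why: Heterogeneous catalytic hydrogenation saturates the disubstituted enone C=C under neutral conditions that leave the arene and the ketal untouched (no new stereocentre).

Step 7
Reactants: 12 saturated ketone
Product: 15 bridged hemiketal arene, via hydrazone 13 (not isolated), via deoxygenated methyl ketal 14 (not isolated)
Conditions: N2H4·H2O, KOH, diethylene glycol, 130 °C then 200 °C; then 2 M HCl, THF, 40 °C
Reagents that add atoms: water O
Why: Wolff–Kishner (Huang-Minlon) reduction removes the neopentyl C3 carbonyl under base, to which the ketal and aryl ethers are inert, and the acidic work-up exchanges the methyl ketal for the hemiketal through the ring-opened hydroxy ketone, which can re-close only with the C7 configuration dictated by C10.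

Step 8
Reactants: 15 bridged hemiketal arene
Product: 16 methoxyquinone lacking the isopropyl group
Conditions: (NH4)2Ce(NO3)6 (2.5 equiv), MeCN/H2O 2:1, 0 °C
Reagents that add atoms: water O
Why: Oxidative demethylation by ceric ammonium nitrate (tetravalent cerium) converts the para-related 11,14-dimethoxy pair into the p-quinone and keeps the 12-methoxy group, without touching the stereocentres.

Step 9
Reactants: 16 methoxyquinone lacking the isopropyl group
Product: 17 komaroviquinone (target)
Conditions: Me2CHCO2H (5 equiv), AgNO3 (0.3 equiv), (NH4)2S2O8 (2 equiv), MeCN/H2O 1:1, 65 °C, dark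
Reagents that add atoms: 2-methylpropanoic acid CC(C)C(=O)O
Why: In this Jacobsen–Torssell (Minisci-type) decarboxylative radical alkylation, divalent silver formed from monovalent silver and persulfate generates the isopropyl radical, which adds to the only unsubstituted quinone carbon (C13, β to the C11 carbonyl) and is re-oxidised to the quinone, with no stereocentre affected.

## Compound list

CIP labels use icetexane numbering. They change between compounds only because substituent priorities change; the spatial arrangement set in step 4 is the same throughout.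

1 | 4-methoxyphenol | COc1ccc(O)cc1 | starting material
2 | 4,4-dimethoxycyclohexa-2,5-dien-1-one | COC1(OC)C=CC(=O)C=C1 | intermediate
3 | 2,4,5-trimethoxybenzoic acid | OC(=O)c1cc(OC)c(OC)cc1OC | starting material
4 | 2,4,5-trimethoxy-6-methylbenzoic acid | Cc1c(C(=O)O)c(OC)cc(OC)c1OC | intermediate
5 | dilithium 2-[(4,4-dimethoxy-1-oxidocyclohexa-2,5-dien-1-yl)methyl]-3,4,6-trimethoxybenzoate | [Li+].[Li+].[O-]C(=O)c1c(OC)cc(OC)c(OC)c1CC1([O-])C=CC(OC)(OC)C=C1 | intermediate
6 | trilithium gem-diolate from MeLi addition to the carboxylate of 5 | [Li+].[Li+].[Li+].CC([O-])([O-])c1c(OC)cc(OC)c(OC)c1CC1([O-])C=CC(OC)(OC)C=C1 | intermediate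
7 | 1-{2-[(1-hydroxy-4,4-dimethoxycyclohexa-2,5-dien-1-yl)methyl]-3,4,6-trimethoxyphenyl}ethan-1-one | CC(=O)c1c(OC)cc(OC)c(OC)c1CC1(O)C=CC(OC)(OC)C=C1 | intermediate
8 | 4-[(2-acetyl-3,5,6-trimethoxyphenyl)methyl]-4-hydroxycyclohexa-2,5-dien-1-one (achiral; in equilibrium with its six-membered cyclic hemiketal) | CC(=O)c1c(OC)cc(OC)c(OC)c1CC1(O)C=CC(=O)C=C1 | intermediate
9 | (5S,7S,10S)-7,10-epoxy-7-hydroxy-11,12,14-trimethoxy-15,16,17,18,19-pentanoricetexa-1,8,11,13-tetraen-3-one (O-10 and H-5 cis) | COc1cc(OC)c2c(C[C@@]34C=CC(=O)C[C@H]3C[C@]2(O)O4)c1OC | intermediate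
10 | (5S,7S,10S)-7,10-epoxy-7,11,12,14-tetramethoxy-15,16,17,18,19-pentanoricetexa-1,8,11,13-tetraen-3-one | COc1cc(OC)c2c(C[C@@]34C=CC(=O)C[C@H]3C[C@]2(OC)O4)c1OC | intermediate
11 | (5R,7S,10R)-7,10-epoxy-7,11,12,14-tetramethoxy-15,16,17-trinoricetexa-1,8,11,13-tetraen-3-one | COc1cc(OC)c2c(C[C@@]34C=CC(=O)C(C)(C)[C@H]3C[C@]2(OC)O4)c1OC | intermediate
12 | (5R,7S,10S)-7,10-epoxy-7,11,12,14-tetramethoxy-15,16,17-trinoricetexa-8,11,13-trien-3-one | COc1cc(OC)c2c(C[C@@]34CCC(=O)C(C)(C)[C@H]3C[C@]2(OC)O4)c1OC | intermediate
13 | hydrazone of 12 at C3 | COc1cc(OC)c2c(C[C@@]34CCC(=NN)C(C)(C)[C@H]3C[C@]2(OC)O4)c1OC | intermediate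
14 | (5R,7S,10S)-7,10-epoxy-7,11,12,14-tetramethoxy-15,16,17-trinoricetexa-8,11,13-triene | COc1cc(OC)c2c(C[C@@]34CCCC(C)(C)[C@H]3C[C@]2(OC)O4)c1OC | intermediate
15 | (5R,7S,10S)-7,10-epoxy-11,12,14-trimethoxy-15,16,17-trinoricetexa-8,11,13-trien-7-ol | COc1cc(OC)c2c(C[C@@]34CCCC(C)(C)[C@H]3C[C@]2(O)O4)c1OC | intermediate
16 | (5R,7S,10S)-7,10-epoxy-7-hydroxy-12-methoxy-15,16,17-trinoricetexa-8,12-diene-11,14-dione | COC1=CC(=O)C2=C(C[C@@]34CCCC(C)(C)[C@H]3C[C@]2(O)O4)C1=O | intermediate
17 | (5R,7S,10S)-7,10-epoxy-7-hydroxy-12-methoxyicetexa-8,12-diene-11,14-dione (komaroviquinone) | COC1=C(C(C)C)C(=O)C2=C(C[C@@]34CCCC(C)(C)[C@H]3C[C@]2(O)O4)C1=O | target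

## Step count and risks

Total steps: 9. Longest linear sequence: 8 (3 → 4 → 8 → 10 → 11 → 12 → 15 → 16 → 17; the branch from 1 is one step).

**Step 4 (most likely to fail).** The seven-membered Michael closure may be slow, the cyclic hemiketal of 8 can divert reversibly by oxa-Michael addition, and the enantioselectivity of the ion pair is untested. The fallback replaces the catalytic enolate by a preformed enol silane and a chiral Lewis acid. Starting from 8, TMSOTf and Et3N give the bis(trimethylsilyl) compound F3 (enol silane of the acetyl group plus the O-10 silyl ether). The N-protonated (S)-o-tolyl oxazaborolidine (triflimide salt) then activates the dienone carbonyl for an intramolecular Mukaiyama–Michael addition to give the silyl dienol ether F4. Dilute HCl removes both silyl groups, and the hydroxy ketone closes to 9, where the fallback rejoins the route (ketalisation to 10 as in step 4).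

**Step 3.** The one-pot union may suffer from competing 1,4-addition of the benzylic dianion to 2 and from sluggish MeLi addition to the hindered carboxylate. The fallback works at the ester oxidation level with an organocerium reagent. Starting from 4, MeI and K2CO3 give methyl 2,4,5-trimethoxy-6-methylbenzoate F1. Lateral lithiation with LiN(iPr)2, transmetalation with anhydrous CeCl3 and addition to 2 give an alkoxide that lactonises onto the ester, forming the isolable spirolactone F2. One equivalent of MeLi at −78 °C adds once to the lactone, and neutral work-up gives 7, where the fallback rejoins the route (dilute acid then gives 8).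

**Step 9.** The isopropyl radical must add at a hindered carbon next to the methoxy group, and the product is light-sensitive. The fallback uses polar halogenation and cross-coupling instead of radical C–H alkylation. Starting from 16, Br2 followed by Et3N gives the 13-bromoquinone F5. Suzuki coupling with isopropenylboronic acid pinacol ester (Pd(PPh3)4, K2CO3) gives the 13-isopropenylquinone F6. H2 over Pd/C saturates the alkene and reduces the quinone to the hydroquinone F7, which air re-oxidises to 17, where the fallback rejoins the route.

## Further compounds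

F1 | step 3 | methyl 2,4,5-trimethoxy-6-methylbenzoate | COC(=O)c1c(OC)cc(OC)c(OC)c1C
F2 | step 3 | 4,4,5',6',8'-pentamethoxyspiro[cyclohexa-2,5-diene-1,3'-isochroman]-1'-one | COc1cc(OC)c2C(=O)OC3(Cc2c1OC)C=CC(OC)(OC)C=C3
F3 | step 4 | 4-({2-[1-(trimethylsilyloxy)ethenyl]-3,5,6-trimethoxyphenyl}methyl)-4-(trimethylsilyloxy)cyclohexa-2,5-dien-1-one | C=C(O[Si](C)(C)C)c1c(OC)cc(OC)c(OC)c1CC1(O[Si](C)(C)C)C=CC(=O)C=C1
F4 | step 4 | ring B-closed 7-ketone with 3-(trimethylsilyloxy)-1,3-diene in ring A and 10-trimethylsilyloxy group (C5 and C10 as in 9) | COc1cc(OC)c2c(C[C@@]3(O[Si](C)(C)C)C=CC(O[Si](C)(C)C)=C[C@H]3CC2=O)c1OC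
F5 | step 9 | 13-bromo derivative of 16 | COC1=C(Br)C(=O)C2=C(C[C@@]34CCCC(C)(C)[C@H]3C[C@]2(O)O4)C1=O
F6 | step 9 | 13-(prop-1-en-2-yl) derivative of 16 | COC1=C(C(C)=C)C(=O)C2=C(C[C@@]34CCCC(C)(C)[C@H]3C[C@]2(O)O4)C1=O
F7 | step 9 | 11,14-hydroquinone of 17 | COc1c(C(C)C)c(O)c2c(C[C@@]34CCCC(C)(C)[C@H]3C[C@]2(O)O4)c1O
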